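**Plan**

- Retrosynthesis: the CH2–aryl bond of the methylene bridge is cut first, giving a Mannich salt of butyrylfilicinic acid (ring A) and the acylchromene (rings B and C). Ring A is then cut at its C(=O)–CMe2 bond and at the bond between the butyryl-bearing carbon and the C–OH carbon that lies between it and the bridge carbon.
- Enabling feature: ring A is a 6,6-dimethylcyclohexa-2,4-dienone with 1,3,5-oxygenation, the product a dienylketene gives on 6π closure when its terminus is a quaternary CMe2 carbon. The acyl-bearing carbon and its C=O neighbour are the two carbons of an ynolate; the other four ring carbons are a vinylketene released from a strained 4,4-dimethylcyclobutenone.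
- Helpers: a triethylsilyl group on the ketene α-carbon (stabilises the ketene and sets the enolate geometry), an ethyl enol ether, and a dioxolane masking the butyryl C=O. All three leave in one acid step.
- Forward order: [2+2] to the cyclobutenone; ring A by ring opening and annulation with the ynolate made in the same flask from the ketal-protected ynone; hydrolysis; Mannich salt. Ring B is acylated; ring C is built by a propargyl Claisen sequence with the para-OH silylated for regiocontrol. The bridge is made last.
- Stereochemistry: the target has no stereocentre. The only geometric issue, the dienylketene double bond, is controlled by the silyl group.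

Key step: step 5

Remark: ring A is drawn in the enol tautomer of the target SMILES throughout; racemic hex-1-yn-3-ol is used because its carbinol carbon ends as the butyryl C=O.

**Route**

Step 1
Reactants: 1 ethoxyethyne
Product: 3 triethyl(ethoxyethynyl)silane, via lithium ethoxyacetylide 2 (not isolated)
Conditions: n-BuLi, THF, -78 °C; Et3SiCl, -78 °C to rt
Reagents that add atoms: chlorotriethylsilane, CC[Si](Cl)(CC)CC
Why: Deprotonation of the acidic alkynyl C–H and silylation of the lithium acetylide should give the C-silyl ynol ether.

Step 2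
Reactants: 3 triethyl(ethoxyethynyl)silane; 4 2-methylpropanoyl chloride
Product: 6 3-ethoxy-4,4-dimethyl-2-(triethylsilyl)cyclobut-2-en-1-one, via dimethylketene 5 (not isolated)
Conditions: Et3N, Et2O, slow addition of 4, rt to reflux
Reagents that add atoms: none
Why: Dimethylketene formed by dehydrochlorination of 4 should undergo the stepwise ketene–ynol ether [2+2] cycloaddition, the silyl-bearing alkyne carbon attacking the ketene carbonyl carbon so that the ethoxy carbon ends next to CMe2.

Step 3
Reactants: 7 hex-1-yn-3-ol (racemic)
Product: 8 hex-1-yn-3-one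
Conditions: Dess–Martin periodinane, CH2Cl2, 0 °C to rt
Reagents that add atoms: none
Why: Dess–Martin oxidation of a secondary propargylic alcohol should stop at the ynone and removes the only stereocentre of 7.

Step 4
Reactants: 8 hex-1-yn-3-one
Product: 9 2-ethynyl-2-propyl-1,3-dioxolane
Conditions: Me3SiOCH2CH2OSiMe3, TMSOTf (cat.), CH2Cl2, -78 to -20 °C
Reagents that add atoms: 1,2-bis(trimethylsilyloxy)ethane, C[Si](C)(C)OCCO[Si](C)(C)C
Why: Noyori ketalization should protect the ynone carbonyl at low temperature without conjugate addition to the triple bond, masking the future butyryl ketone.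

Step 5
Reactants: 6 3-ethoxy-4,4-dimethyl-2-(triethylsilyl)cyclobut-2-en-1-one; 9 2-ethynyl-2-propyl-1,3-dioxolane
Product: 15 5-ethoxy-3-hydroxy-6,6-dimethyl-2-(2-propyl-1,3-dioxolan-2-yl)-4-(triethylsilyl)cyclohexa-2,4-dien-1-one, via lithium acetylide 10 (not isolated), via lithium ynolate 11 (not isolated), via silylvinylketene 12 (not isolated), via lithium oxidodienylketene 13 (not isolated), via lithium dienolate 14 (not isolated)
Conditions: 9 (slight excess), n-BuLi, THF, -78 °C; t-BuOOLi [from t-BuOOH and LiN(SiMe3)2], -78 to 0 °C, then -78 °C; 6, hν (300 nm), Et2O, -78 °C, added cold by cannula; -78 °C to rt; AcOH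
Reagents that add atoms: tert-butyl hydroperoxide, CC(C)(C)OO
Why: The lithium acetylide 10 is oxidised by lithium tert-butylperoxide to the ynolate 11 (Julia ynolate synthesis), while irradiation opens the strained cyclobutenone 6 by 4π-electrocyclic cleavage of its C(=O)–CMe2 bond to the silylvinylketene 12. The ynolate carbon is then acylated by the ketene carbon (first new C–C bond) to give the 3-oxidodienylketene 13, which should close thermally by disrotatory 6π electrocyclization between the new ketene carbon and the CMe2 terminus (second new C–C bond). The closest known reaction type is the benzannulation of (trialkylsilyl)vinylketenes with lithium ynolates; here the quaternary CMe2 terminus forbids tautomerization to a phenol, so the 6,6-dimethylcyclohexa-2,4-dienone enolate 14 is the end point. Ring A closes in the 6π-electrocyclic mode with all six ring atoms in the hexatriene, and no stereocentre is formed. The step needs C- rather than O-acylation of the ynolate, which is inherent to ynolates with ketenes, capture of the ketene by the ynolate rather than by the hindered, aggregated lithium tert-butoxide formed beside it, and an enolate double bond with the ketenyl group cis to the alkenyl arm; the Et3Si group on the ketene α-carbon should secure the last point by steering the in-plane attack to the far side and, through the α-silyl allyl-anion resonance form, letting a wrong isomer equilibrate. The silyl group also keeps 12 from dimerizing, and generating 12 at -78 °C avoids a 1,5-hydrogen shift from its cis methyl group before trapping.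

Step 6
Reactants: 15 5-ethoxy-3-hydroxy-6,6-dimethyl-2-(2-propyl-1,3-dioxolan-2-yl)-4-(triethylsilyl)cyclohexa-2,4-dien-1-one
Product: 16 2-butanoyl-3,5-dihydroxy-6,6-dimethylcyclohexa-2,4-dien-1-one (butyrylfilicinic acid)
Conditions: 2 M aq. HCl, THF, 60 °C
Reagents that add atoms: water, O
Why: Aqueous acid should protonate the β-silyl enol ether at the silyl-bearing carbon (protodesilylation) and hydrolyse both the vinylogous ester and the dioxolane, the product being the stable chelated enol of the β-triketone.

Step 7
Reactants: 16 butyrylfilicinic acid; 17 N,N-dimethylmethaniminium iodide (Eschenmoser's salt)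
Product: 18 [(3-butanoyl-2,6-dihydroxy-5,5-dimethyl-4-oxocyclohexa-2,6-dien-1-yl)methyl]dimethylammonium iodide (ring-carbon Mannich base of 16 as hydroiodide)
Conditions: MeCN/CH2Cl2, rt; salt collected by filtration
Reagents that add atoms: none
Why: In this Mannich reaction the only free ring carbon of the enolised 1,3-dione, flanked by two C–OH carbons, should attack the preformed iminium ion, and precipitation of the hydroiodide stops the reaction at mono-aminomethylation.

Step 8
Reactants: 19 benzene-1,3,5-triol (phloroglucinol); 20 butanoyl chloride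
Product: 21 1-(2,4,6-trihydroxyphenyl)butan-1-one
Conditions: AlCl3, PhNO2/CH2Cl2, rt to 60 °C; aq. HCl work-up
Reagents that add atoms: none
Why: Friedel–Crafts acylation of the highly activated phloroglucinol should stop after one acyl group, which deactivates the ring.

Step 9
Reactants: 21 1-(2,4,6-trihydroxyphenyl)butan-1-one
Product: 22 1-{2,6-dihydroxy-4-[(triisopropylsilyl)oxy]phenyl}butan-1-one
Conditions: i-Pr3SiCl (1 equiv), imidazole, DMF/CH2Cl2, 0 °C
Reagents that add atoms: chlorotriisopropylsilane, CC(C)[Si](Cl)(C(C)C)C(C)C
Why: The 4-OH, para to the ketone, is the most acidic and least hindered hydroxyl and is not part of the C=O chelate, so the bulky silyl chloride should react there selectively (phenol silylation).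

Step 10
Reactants: 22 1-{2,6-dihydroxy-4-[(triisopropylsilyl)oxy]phenyl}butan-1-one; 23 3-chloro-3-methylbut-1-yne
Product: 24 1-{2-hydroxy-6-[(2-methylbut-3-yn-2-yl)oxy]-4-[(triisopropylsilyl)oxy]phenyl}butan-1-one
Conditions: DBU, CuCl2 (cat.), MeCN, 0 °C
Reagents that add atoms: none
Why: Copper-catalysed propargylic etherification of a phenol with a tertiary propargylic chloride should stop at the mono-ether, because after one of the two equivalent ortho hydroxyls has reacted the other is locked in the ketone chelate.

Step 11
Reactants: 24 1-{2-hydroxy-6-[(2-methylbut-3-yn-2-yl)oxy]-4-[(triisopropylsilyl)oxy]phenyl}butan-1-one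
Product: 27 1-{7-hydroxy-2,2-dimethyl-5-[(triisopropylsilyl)oxy]-2H-chromen-8-yl}butan-1-one, via allenylphenol 25 (not isolated), via ortho-quinone methide 26 (not isolated)
Conditions: xylenes, 140 °C
Reagents that add atoms: none
Why: Aromatic propargyl Claisen rearrangement to the only free ortho carbon, tautomerization, 1,5-hydrogen shift and oxa-6π electrocyclization should build ring C with its oxygen next to the acyl-bearing carbon.

Step 12
Reactants: 27 1-{7-hydroxy-2,2-dimethyl-5-[(triisopropylsilyl)oxy]-2H-chromen-8-yl}butan-1-one
Product: 28 1-(5,7-dihydroxy-2,2-dimethyl-2H-chromen-8-yl)butan-1-one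
Conditions: Bu4NF, AcOH, THF, 0 °C
Reagents that add atoms: none
Why: Buffered fluoride should cleave the aryl silyl ether while leaving the acid-sensitive chromene double bond and the ketone untouched.

Step 13
Reactants: 18 Mannich hydroiodide of butyrylfilicinic acid; 28 1-(5,7-dihydroxy-2,2-dimethyl-2H-chromen-8-yl)butan-1-one
Product: 30 target, via methylene trione 29 (not isolated)
Conditions: NaOAc (1 equiv), 1,4-dioxane, 80 °C
Reagents that add atoms: none
Why: Thermal loss of dimethylamine from the Mannich base should give the 2-methylene-1,3-dione 29, a strong Michael acceptor, which is captured by C6 of 28, the only free aromatic carbon and activated by two ortho hydroxyls (Friedel–Crafts-type Michael addition), closing the methylene bridge.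

**Compound list**

1 | ethoxyethyne | C#COCC | starting material
2 | lithium ethoxyacetylide (formed in the flask) | [Li]C#COCC | intermediate
3 | triethyl(ethoxyethynyl)silane | CCOC#C[Si](CC)(CC)CC | intermediate
4 | 2-methylpropanoyl chloride | CC(C)C(Cl)=O | starting material
5 | dimethylketene (formed in the flask) | CC(C)=C=O | intermediate
6 | 3-ethoxy-4,4-dimethyl-2-(triethylsilyl)cyclobut-2-en-1-one | CCOC1=C([Si](CC)(CC)CC)C(=O)C1(C)C | intermediate
7 | hex-1-yn-3-ol (racemic) | CCCC(O)C#C | starting material
8 | hex-1-yn-3-one | CCCC(=O)C#C | intermediate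
9 | 2-ethynyl-2-propyl-1,3-dioxolane | CCCC1(C#C)OCCO1 | intermediate
10 | lithium acetylide of 9 (formed in the flask) | CCCC1(C#C[Li])OCCO1 | intermediate
11 | lithium 2-(2-propyl-1,3-dioxolan-2-yl)ethynolate (formed in the flask) | CCCC1(C#C[O-])OCCO1.[Li+] | intermediate
12 | 3-ethoxy-4-methyl-2-(triethylsilyl)penta-1,3-dien-1-one (silylvinylketene, formed in the flask) | CCOC(=C(C)C)C(=C=O)[Si](CC)(CC)CC | intermediate
13 | lithium 3-oxidodienylketene, ketenyl group cis to the alkenyl arm (formed in the flask) | CCCC1(OCCO1)C(=C=O)/C([O-])=C(/[Si](CC)(CC)CC)C(OCC)=C(C)C.[Li+] | intermediate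
14 | lithium enolate of 15 (formed in the flask) | CCCC1(OCCO1)C2=C([O-])C([Si](CC)(CC)CC)=C(OCC)C(C)(C)C2=O.[Li+] | intermediate
15 | 5-ethoxy-3-hydroxy-6,6-dimethyl-2-(2-propyl-1,3-dioxolan-2-yl)-4-(triethylsilyl)cyclohexa-2,4-dien-1-one | CCCC1(OCCO1)C2=C(O)C([Si](CC)(CC)CC)=C(OCC)C(C)(C)C2=O | intermediate
16 | 2-butanoyl-3,5-dihydroxy-6,6-dimethylcyclohexa-2,4-dien-1-one (butyrylfilicinic acid) | CCCC(=O)C1=C(O)C=C(O)C(C)(C)C1=O | intermediate
17 | N,N-dimethylmethaniminium iodide (Eschenmoser's salt) | C=[N+](C)C.[I-] | starting material
18 | [(3-butanoyl-2,6-dihydroxy-5,5-dimethyl-4-oxocyclohexa-2,6-dien-1-yl)methyl]dimethylammonium iodide | CCCC(=O)C1=C(O)C(C[NH+](C)C)=C(O)C(C)(C)C1=O.[I-] | intermediate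
19 | benzene-1,3,5-triol (phloroglucinol) | Oc1cc(O)cc(O)c1 | starting material
20 | butanoyl chloride | CCCC(Cl)=O | starting material
21 | 1-(2,4,6-trihydroxyphenyl)butan-1-one | CCCC(=O)c1c(O)cc(O)cc1O | intermediate
22 | 1-{2,6-dihydroxy-4-[(triisopropylsilyl)oxy]phenyl}butan-1-one | CCCC(=O)c1c(O)cc(O[Si](C(C)C)(C(C)C)C(C)C)cc1O | intermediate
23 | 3-chloro-3-methylbut-1-yne | CC(C)(Cl)C#C | starting material
24 | 1-{2-hydroxy-6-[(2-methylbut-3-yn-2-yl)oxy]-4-[(triisopropylsilyl)oxy]phenyl}butan-1-one | CCCC(=O)c1c(O)cc(O[Si](C(C)C)(C(C)C)C(C)C)cc1OC(C)(C)C#C | intermediate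
25 | 1-{2,6-dihydroxy-3-(3-methylbuta-1,2-dienyl)-4-[(triisopropylsilyl)oxy]phenyl}butan-1-one (allenylphenol, formed in the flask) | CCCC(=O)c1c(O)cc(O[Si](C(C)C)(C(C)C)C(C)C)c(C=C=C(C)C)c1O | intermediate
26 | ortho-quinone methide with the 3-methylbut-2-enylidene chain syn to the ring C=O (formed in the flask) | O=C1/C(=C\C=C(C)C)C(O[Si](C(C)C)(C(C)C)C(C)C)=CC(O)=C1C(=O)CCC | intermediate
27 | 1-{7-hydroxy-2,2-dimethyl-5-[(triisopropylsilyl)oxy]-2H-chromen-8-yl}butan-1-one | CCCC(=O)c1c(O)cc(O[Si](C(C)C)(C(C)C)C(C)C)c2C=CC(C)(C)Oc12 | intermediate
28 | 1-(5,7-dihydroxy-2,2-dimethyl-2H-chromen-8-yl)butan-1-one | CCCC(=O)c1c(O)cc(O)c2C=CC(C)(C)Oc12 | intermediate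
29 | 2-butanoyl-3-hydroxy-6,6-dimethyl-4-methylidenecyclohex-2-ene-1,5-dione (formed in the flask) | CCCC(=O)C1=C(O)C(=C)C(=O)C(C)(C)C1=O | intermediate
30 | target | CCCC(=O)C1=C(O)C(Cc2c(O)c3c(c(C(=O)CCC)c2O)OC(C)(C)C=C3)=C(O)C(C)(C)C1=O | target

**Step count and risks**

Total step count: 13. Longest linear sequence: 6 steps (steps 3, 4, 5, 6, 7 and 13).

Steps most likely to fail:

1. Step 5. The ketene may be captured by lithium tert-butoxide instead of the ynolate, the ynolate may be acylated with the ketenyl group trans to the alkenyl arm so that the electrocyclization cannot occur, or the vinylketene may be lost by incomplete photochemical opening or hydrogen shift before it is trapped. Fallback, setting out from 21 and coming back at 16: butyrylphloroglucinol 21 is dearomatised by twofold C-methylation at one ring carbon (MeI, NaOMe, MeOH, 0 °C to rt), a known entry to acylfilicinic acids. The reaction passes through the mono-C-methyl compound 1-(2,4,6-trihydroxy-3-methylphenyl)butan-1-one F1 and should give 16, from which the route continues with step 7. Ring A is then inherited from the arene instead of being built by annulation.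

2. Step 2. Dimerization of dimethylketene may outrun the cycloaddition to the hindered silyl ynol ether. Fallback, setting out from 3 and coming back at 6: N,N-dimethylisobutyramide, Tf2O and 2,4,6-collidine in CH2Cl2 give the far more electrophilic keteniminium salt N-methyl-N-(2-methylprop-1-en-1-ylidene)methanaminium triflate F2. Its [2+2] cycloaddition with 3 should give, with the same orientation, the cyclobuteniminium salt 3-ethoxy-N,N,4,4-tetramethyl-2-(triethylsilyl)cyclobut-2-en-1-iminium triflate F3, and hydrolysis with aqueous NaHCO3 returns to 6.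

3. Step 13. Retro-Mannich scrambling may lead to homodimer formation, or the chromene may degrade on heating. Fallback, setting out from 28 (with 17) and coming back at 30: the roles are inverted. Compound 28 is aminomethylated at C6 with 17 to give the chromene Mannich hydroiodide [(8-butanoyl-5,7-dihydroxy-2,2-dimethyl-2H-chromen-6-yl)methyl]dimethylammonium iodide F4. Heating F4 with 16 and NaOAc in 1,4-dioxane at 100 °C should generate the ortho-quinone methide of ring B, 8-butanoyl-7-hydroxy-2,2-dimethyl-6-methylidene-2H-chromen-5(6H)-one F5, which the nucleophilic free ring carbon of 16 should capture to give 30.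

**Further compounds**

F1 | step 5 | 1-(2,4,6-trihydroxy-3-methylphenyl)butan-1-one | CCCC(=O)c1c(O)cc(O)c(C)c1O
F2 | step 2 | N-methyl-N-(2-methylprop-1-en-1-ylidene)methanaminium triflate | CC(C)=C=[N+](C)C.[O-]S(=O)(=O)C(F)(F)F
F3 | step 2 | 3-ethoxy-N,N,4,4-tetramethyl-2-(triethylsilyl)cyclobut-2-en-1-iminium triflate | CCOC1=C([Si](CC)(CC)CC)C(=[N+](C)C)C1(C)C.[O-]S(=O)(=O)C(F)(F)F
F4 | step 13 | [(8-butanoyl-5,7-dihydroxy-2,2-dimethyl-2H-chromen-6-yl)methyl]dimethylammonium iodide | CCCC(=O)c1c(O)c(C[NH+](C)C)c(O)c2C=CC(C)(C)Oc12.[I-]
F5 | step 13 | 8-butanoyl-7-hydroxy-2,2-dimethyl-6-methylidene-2H-chromen-5(6H)-one | CCCC(=O)C1=C(O)C(=C)C(=O)C2=C1OC(C)(C)C=C2
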